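**Retrosynthetic overview**
- The C6–O ester bond is made last by Mitsunobu inversion, joining the 6S amino alcohol of the core to the O-silylated (2E,6S)-8-hydroxy-2,6-dimethyloct-2-enoic acid prepared from (S)-citronellol.
- Feature on which the strategy rests: in the cyclopenta[c]pyridine core, C5 is a CH2 next to the oxygen-bearing C6, and C4a–C4 is a CH–CH(CH3) pair in the piperidine ring. The C4a–C5 bond is therefore cut to a C5 α-keto radical and a C4a=C4(CH3) ring alkene, with hydrogen added at C4.
- Ring order: the piperidine ring first, as a 5-methyl-1,2,3,6-tetrahydropyridine closed by ring-closing metathesis; the cyclopentanone second, closed by the radical step.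
- C7a, the only stereocentre carried into the key step, is set by iridium-catalysed branched allylic alkylation of dimethyl malonate. The malonate carbon becomes C7, one ester carbon becomes C6, and C5 is added as a diazomethane carbon.

Key step: step 10

Assumption: the (Sa,S,S) enantiomer of the phosphoramidite ligand is taken to deliver the (R)-configured branched malonate in step 4; should the sense of induction be the opposite, the (Ra,R,R) ligand is used with no other change.

**Step 1**
Reactants: 1 methyl (E)-4-bromobut-2-enoate; 2 2-methylprop-2-en-1-amine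
Product: 4 methyl (E)-4-[(methoxycarbonyl)(2-methylprop-2-enyl)amino]but-2-enoate, via secondary amine 3 (not isolated)
Conditions: 2 (3 equiv), K2CO3, THF, 0 °C → rt; filter, concentrate; then ClCO2Me, Et3N, CH2Cl2, 0 °C
Reagents that add atoms: methyl chloroformate, COC(=O)Cl
Why: SN2 N-alkylation of the primary amine at the allylic bromide (excess amine suppresses dialkylation) followed by N-acylation with the chloroformate should give the carbamate with the E geometry of the crotonate carried through.

**Step 2**
Reactants: 4 methyl (E)-4-[(methoxycarbonyl)(2-methylprop-2-enyl)amino]but-2-enoate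
Product: 5 methyl N-[(E)-4-hydroxybut-2-enyl]-N-(2-methylprop-2-enyl)carbamate
Conditions: DIBAL-H (2.3 equiv), CH2Cl2, −78 °C; Rochelle salt work-up
Reagents that add atoms: none
Why: DIBAL-H 1,2-reduction of the enoate should give the (E)-allylic alcohol at −78 °C, where the less electrophilic N,N-dialkyl carbamate is not attacked.

**Step 3**
Reactants: 5 methyl N-[(E)-4-hydroxybut-2-enyl]-N-(2-methylprop-2-enyl)carbamate
Product: 6 methyl N-[(E)-4-(methoxycarbonyloxy)but-2-enyl]-N-(2-methylprop-2-enyl)carbamate
Conditions: ClCO2Me, pyridine, CH2Cl2, 0 °C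
Reagents that add atoms: methyl chloroformate, COC(=O)Cl
Why: O-acylation of the primary allylic alcohol with the chloroformate installs the methyl carbonate leaving group that the iridium catalyst needs, on an (E)-alkene as that catalyst requires.

**Step 4**
Reactants: 6 methyl N-[(E)-4-(methoxycarbonyloxy)but-2-enyl]-N-(2-methylprop-2-enyl)carbamate; 7 dimethyl malonate
Product: 8 dimethyl 2-[(2R)-1-[(methoxycarbonyl)(2-methylprop-2-enyl)amino]but-3-en-2-yl]propanedioate
Conditions: [Ir(cod)Cl]2 (2 mol%), (Sa,S,S)-O,O′-(1,1′-binaphthyl-2,2′-diyl)-N,N-bis(1-phenylethyl)phosphoramidite (4 mol%), TBD (8 mol%), THF, rt; then 6 and 7 (1.5 equiv), 50 °C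
Reagents that add atoms: none
Why: Iridium-catalysed asymmetric allylic alkylation under salt-free conditions (the methoxide released from the carbonate deprotonates the malonate) should attack the substituted allyl terminus to give the branched product, and the cyclometallated Ir–phosphoramidite fixes the allyl face so that the future C7a is set as R.

**Step 5**
Reactants: 8 dimethyl 2-[(2R)-1-[(methoxycarbonyl)(2-methylprop-2-enyl)amino]but-3-en-2-yl]propanedioate
Product: 9 dimethyl 2-[(2R)-1-[(methoxycarbonyl)(2-methylprop-2-enyl)amino]but-3-en-2-yl]-2-methylpropanedioate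
Conditions: NaH, THF/DMF, 0 °C; MeI, 0 °C → rt
Reagents that add atoms: iodomethane, CI
Why: Malonate C-alkylation at the only acidic C–H installs the future C7 methyl, and the neighbouring stereocentre is not acidic and is left untouched.

**Step 6**
Reactants: 9 dimethyl 2-[(2R)-1-[(methoxycarbonyl)(2-methylprop-2-enyl)amino]but-3-en-2-yl]-2-methylpropanedioate
Product: 10 dimethyl 2-[(3R)-1-(methoxycarbonyl)-5-methyl-1,2,3,6-tetrahydropyridin-3-yl]-2-methylpropanedioate
Conditions: Grubbs second-generation catalyst (5 mol%), CH2Cl2 (0.01 M), 40 °C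
Reagents that add atoms: none
Why: Ring-closing metathesis of the vinyl and 2-methylallyl groups should close the six-membered tetrahydropyridine with its trisubstituted C4a=C4(CH3) alkene, the allylic stereocentre taking no part.

**Step 7**
Reactants: 10 dimethyl 2-[(3R)-1-(methoxycarbonyl)-5-methyl-1,2,3,6-tetrahydropyridin-3-yl]-2-methylpropanedioate
Product: 11 methyl 2-[(3R)-1-(methoxycarbonyl)-5-methyl-1,2,3,6-tetrahydropyridin-3-yl]propanoate (both C2 epimers)
Conditions: LiCl (3 equiv), H2O (2 equiv), DMSO, 160 °C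
Reagents that add atoms: none
Why: Krapcho dealkoxycarbonylation (chloride SN2 at an ester methyl, loss of CO2, protonation) removes one ester, the carbamate methyl being no more activated than the surviving mono-ester; the side-chain centre (future C7) forms as both epimers and is corrected in step 10.

**Step 8**
Reactants: 11 methyl 2-[(3R)-1-(methoxycarbonyl)-5-methyl-1,2,3,6-tetrahydropyridin-3-yl]propanoate
Product: 12 2-[(3R)-1-(methoxycarbonyl)-5-methyl-1,2,3,6-tetrahydropyridin-3-yl]propanoic acid (both C2 epimers)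
Conditions: LiOH·H2O (3 equiv), THF/MeOH/H2O, rt; 1 M HCl to pH 3
Reagents that add atoms: lithium hydroxide, [Li+].[OH-]
Why: Saponification of the methyl ester at room temperature should be selective, because the N,N-dialkyl methyl carbamate hydrolyses far more slowly.

**Step 9**
Reactants: 12 2-[(3R)-1-(methoxycarbonyl)-5-methyl-1,2,3,6-tetrahydropyridin-3-yl]propanoic acid
Product: 15 methyl (3R)-3-(4-bromo-3-oxobutan-2-yl)-5-methyl-3,6-dihydro-2H-pyridine-1-carboxylate (both side-chain epimers), via acid chloride 13 (not isolated), via diazoketone 14 (not isolated)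
Conditions: (COCl)2, DMF (cat.), CH2Cl2, 0 °C → rt; concentrate; TMSCHN2 (2.2 equiv), THF/MeCN, 0 °C; then 48% aq HBr, 0 °C
Reagents that add atoms: oxalyl chloride, ClC(=O)C(=O)Cl (chlorine of 13 only); trimethylsilyldiazomethane, C[Si](C)(C)C=[N+]=[N-]; hydrogen bromide, Br
Why: Acid chloride formation, C-acylation of the diazoalkane to the α-diazoketone (first half of an Arndt–Eistert sequence) and protonation with displacement of N2 by bromide should give the bromomethyl ketone with the added carbon C5, the alkene surviving brief cold HBr.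

**Step 10**
Reactants: 15 methyl (3R)-3-(4-bromo-3-oxobutan-2-yl)-5-methyl-3,6-dihydro-2H-pyridine-1-carboxylate
Product: 17 methyl (4R,4aS,7S,7aR)-4,7-dimethyl-6-oxo-octahydro-2H-cyclopenta[c]pyridine-2-carboxylate, via C7-epimeric ketone 16 (not isolated)
Conditions: Bu3SnH (1.3 equiv) + AIBN (0.15 equiv) by syringe pump over 6 h into 15 (0.01 M), PhH, 80 °C; KF/silica filtration; then NaOMe (0.3 equiv), MeOH, rt
Reagents that add atoms: none
Why: The stannyl radical abstracts bromine to give the electrophilic C5 α-keto radical, which adds to C4a of the electron-rich ring alkene (bond C4a–C5), and the tertiary C4 radical then takes hydrogen from Bu3SnH to carry the chain. The closest known reaction type is the tin-hydride-mediated reductive 5-exo cyclisation of α-halo ketones onto alkenes. The cyclopentanone closes 5-exo-trig, because 6-endo attack at C4 would have to form a quaternary centre in a bridged ring against the methyl group. C4a is set by the tether, since the three-atom chain on C7a reaches only its own face of the alkene and the fusion must be cis; C4 is set by hydrogen transfer to the convex face, anti to the new C4a–C5 bond, placing H4 cis to H4a; C7 is then brought by methoxide enolisation to the more stable exo-methyl configuration trans to C1. The step needs ring closure to outrun direct reduction, which polarity matching, high dilution and slow hydride addition should secure, and convex-face hydrogen delivery, which the folded cis-bicycle should secure.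

**Step 11**
Reactants: 17 methyl (4R,4aS,7S,7aR)-4,7-dimethyl-6-oxo-octahydro-2H-cyclopenta[c]pyridine-2-carboxylate
Product: 18 methyl (4R,4aS,6S,7S,7aR)-6-hydroxy-4,7-dimethyl-octahydro-2H-cyclopenta[c]pyridine-2-carboxylate
Conditions: NaBH4, MeOH, −20 °C
Reagents that add atoms: none
Why: Borohydride reduction should deliver hydride to the convex face (the side of H4a and H7a), which is also the trajectory small hydrides prefer in 2-methylcyclopentanones, so the hydroxyl is placed on the concave face trans to the C7 methyl (6S).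

**Step 12**
Reactants: 18 methyl (4R,4aS,6S,7S,7aR)-6-hydroxy-4,7-dimethyl-octahydro-2H-cyclopenta[c]pyridine-2-carboxylate
Product: 19 (4R,4aS,6S,7S,7aR)-2,4,7-trimethyl-octahydro-1H-cyclopenta[c]pyridin-6-ol
Conditions: LiAlH4, THF, 0 °C → reflux; Fieser work-up
Reagents that add atoms: none
Why: LiAlH4 reduction of the methyl carbamate should give the N-methyl amine while the alkoxide is inert and no stereocentre is touched.

**Step 13**
Reactants: 20 (S)-citronellol, (3S)-3,7-dimethyloct-6-en-1-ol
Product: 21 tert-butyl{[(3S)-3,7-dimethyloct-6-en-1-yl]oxy}dimethylsilane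
Conditions: TBSCl, imidazole, DMF, rt
Reagents that add atoms: tert-butyldimethylsilyl chloride, CC(C)(C)[Si](C)(C)Cl
Why: Imidazole-promoted silylation protects the primary alcohol through the oxidation, olefination and Mitsunobu steps.

**Step 14**
Reactants: 21 tert-butyl{[(3S)-3,7-dimethyloct-6-en-1-yl]oxy}dimethylsilane
Product: 22 (4S)-6-[(tert-butyldimethylsilyl)oxy]-4-methylhexanal
Conditions: O3, CH2Cl2, −78 °C; then PPh3, −78 °C → rt
Reagents that add atoms: ozone, [O-][O+]=O
Why: Ozonolysis of the trisubstituted alkene with reductive work-up should give the aldehyde without touching the remote stereocentre or the silyl ether.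

**Step 15**
Reactants: 22 (4S)-6-[(tert-butyldimethylsilyl)oxy]-4-methylhexanal; 23 ethyl 2-(triphenyl-λ5-phosphanylidene)propanoate
Product: 24 ethyl (2E,6S)-8-[(tert-butyldimethylsilyl)oxy]-2,6-dimethyloct-2-enoate
Conditions: CH2Cl2, rt
Reagents that add atoms: none
Why: Wittig olefination with the stabilised α-methyl ylide should give the trisubstituted (E)-enoate, the geometry following from reversible, thermodynamically controlled oxaphosphetane formation.

**Step 16**
Reactants: 24 ethyl (2E,6S)-8-[(tert-butyldimethylsilyl)oxy]-2,6-dimethyloct-2-enoate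
Product: 25 (2E,6S)-8-[(tert-butyldimethylsilyl)oxy]-2,6-dimethyloct-2-enoic acid
Conditions: LiOH·H2O, THF/MeOH/H2O, 40 °C; cold 0.5 M HCl to pH 4
Reagents that add atoms: lithium hydroxide, [Li+].[OH-]
Why: Saponification of the ethyl ester should leave the primary TBS ether intact, since it tolerates aqueous LiOH and a brief mildly acidic work-up.

**Step 17**
Reactants: 19 (4R,4aS,6S,7S,7aR)-2,4,7-trimethyl-octahydro-1H-cyclopenta[c]pyridin-6-ol; 25 (2E,6S)-8-[(tert-butyldimethylsilyl)oxy]-2,6-dimethyloct-2-enoic acid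
Product: 26 (4R,4aS,6R,7S,7aR)-2,4,7-trimethyl-octahydro-1H-cyclopenta[c]pyridin-6-yl (2E,6S)-8-[(tert-butyldimethylsilyl)oxy]-2,6-dimethyloct-2-enoate
Conditions: PPh3, DIAD, THF, 0 °C → rt
Reagents that add atoms: none
Why: In this Mitsunobu esterification the alkoxyphosphonium ion of 19 is displaced by the carboxylate of 25 with inversion, turning the 6S alcohol into the 6R ester with oxygen cis to the C7 methyl as in the target.

**Step 18**
Reactants: 26 (4R,4aS,6R,7S,7aR)-2,4,7-trimethyl-octahydro-1H-cyclopenta[c]pyridin-6-yl (2E,6S)-8-[(tert-butyldimethylsilyl)oxy]-2,6-dimethyloct-2-enoate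
Product: 27 (4R,4aS,6R,7S,7aR)-2,4,7-trimethyl-octahydro-1H-cyclopenta[c]pyridin-6-yl (2E,6S)-8-hydroxy-2,6-dimethyloct-2-enoate (CNP0306711.1)
Conditions: HF·pyridine, THF/pyridine, 0 °C → rt; NaHCO3 work-up
Reagents that add atoms: none
Why: Fluoride cleavage of the primary silyl ether should leave the ester, the enoate and the tertiary amine intact and give the target.

**Compound list**
1 | methyl (E)-4-bromobut-2-enoate | COC(=O)/C=C/CBr | starting material
2 | 2-methylprop-2-en-1-amine (2-methylallylamine) | CC(=C)CN | starting material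
3 | methyl (E)-4-[(2-methylprop-2-enyl)amino]but-2-enoate | COC(=O)/C=C/CNCC(C)=C | intermediate (not isolated)
4 | methyl (E)-4-[(methoxycarbonyl)(2-methylprop-2-enyl)amino]but-2-enoate | COC(=O)/C=C/CN(CC(C)=C)C(=O)OC | intermediate
5 | methyl N-[(E)-4-hydroxybut-2-enyl]-N-(2-methylprop-2-enyl)carbamate | OC/C=C/CN(CC(C)=C)C(=O)OC | intermediate
6 | methyl N-[(E)-4-(methoxycarbonyloxy)but-2-enyl]-N-(2-methylprop-2-enyl)carbamate | COC(=O)OC/C=C/CN(CC(C)=C)C(=O)OC | intermediate
7 | dimethyl malonate | COC(=O)CC(=O)OC | starting material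
8 | dimethyl 2-[(2R)-1-[(methoxycarbonyl)(2-methylprop-2-enyl)amino]but-3-en-2-yl]propanedioate | C=C[C@@H](CN(CC(C)=C)C(=O)OC)C(C(=O)OC)C(=O)OC | intermediate
9 | dimethyl 2-[(2R)-1-[(methoxycarbonyl)(2-methylprop-2-enyl)amino]but-3-en-2-yl]-2-methylpropanedioate | C=C[C@@H](CN(CC(C)=C)C(=O)OC)C(C)(C(=O)OC)C(=O)OC | intermediate
10 | dimethyl 2-[(3R)-1-(methoxycarbonyl)-5-methyl-1,2,3,6-tetrahydropyridin-3-yl]-2-methylpropanedioate | COC(=O)N1C[C@H](C=C(C)C1)C(C)(C(=O)OC)C(=O)OC | intermediate
11 | methyl 2-[(3R)-1-(methoxycarbonyl)-5-methyl-1,2,3,6-tetrahydropyridin-3-yl]propanoate, both C2 epimers | COC(=O)N1C[C@H](C=C(C)C1)C(C)C(=O)OC | intermediate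
12 | 2-[(3R)-1-(methoxycarbonyl)-5-methyl-1,2,3,6-tetrahydropyridin-3-yl]propanoic acid, both C2 epimers | COC(=O)N1C[C@H](C=C(C)C1)C(C)C(=O)O | intermediate
13 | 2-[(3R)-1-(methoxycarbonyl)-5-methyl-1,2,3,6-tetrahydropyridin-3-yl]propanoyl chloride, both C2 epimers | COC(=O)N1C[C@H](C=C(C)C1)C(C)C(=O)Cl | intermediate (not isolated)
14 | methyl (3R)-3-(4-diazo-3-oxobutan-2-yl)-5-methyl-3,6-dihydro-2H-pyridine-1-carboxylate, both side-chain epimers | COC(=O)N1C[C@H](C=C(C)C1)C(C)C(=O)C=[N+]=[N-] | intermediate (not isolated)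
15 | methyl (3R)-3-(4-bromo-3-oxobutan-2-yl)-5-methyl-3,6-dihydro-2H-pyridine-1-carboxylate, both side-chain epimers | COC(=O)N1C[C@H](C=C(C)C1)C(C)C(=O)CBr | intermediate
16 | methyl (4R,4aS,7aR)-4,7-dimethyl-6-oxo-octahydro-2H-cyclopenta[c]pyridine-2-carboxylate, both C7 epimers | O=C1C[C@@H]2[C@@H](CN(C(=O)OC)C[C@@H]2C)C1C | intermediate (not isolated)
17 | methyl (4R,4aS,7S,7aR)-4,7-dimethyl-6-oxo-octahydro-2H-cyclopenta[c]pyridine-2-carboxylate | O=C1C[C@@H]2[C@@H](CN(C(=O)OC)C[C@@H]2C)[C@@H]1C | intermediate
18 | methyl (4R,4aS,6S,7S,7aR)-6-hydroxy-4,7-dimethyl-octahydro-2H-cyclopenta[c]pyridine-2-carboxylate | O[C@H]1C[C@@H]2[C@@H](CN(C(=O)OC)C[C@@H]2C)[C@@H]1C | intermediate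
19 | (4R,4aS,6S,7S,7aR)-2,4,7-trimethyl-octahydro-1H-cyclopenta[c]pyridin-6-ol | O[C@H]1C[C@@H]2[C@@H](CN(C)C[C@@H]2C)[C@@H]1C | intermediate
20 | (S)-citronellol, (3S)-3,7-dimethyloct-6-en-1-ol | C[C@@H](CCC=C(C)C)CCO | starting material
21 | tert-butyl{[(3S)-3,7-dimethyloct-6-en-1-yl]oxy}dimethylsilane | C[C@@H](CCC=C(C)C)CCO[Si](C)(C)C(C)(C)C | intermediate
22 | (4S)-6-[(tert-butyldimethylsilyl)oxy]-4-methylhexanal | C[C@@H](CCC=O)CCO[Si](C)(C)C(C)(C)C | intermediate
23 | ethyl 2-(triphenyl-λ5-phosphanylidene)propanoate | CCOC(=O)C(C)=P(c1ccccc1)(c1ccccc1)c1ccccc1 | starting material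
24 | ethyl (2E,6S)-8-[(tert-butyldimethylsilyl)oxy]-2,6-dimethyloct-2-enoate | CCOC(=O)/C(C)=C/CC[C@H](C)CCO[Si](C)(C)C(C)(C)C | intermediate
25 | (2E,6S)-8-[(tert-butyldimethylsilyl)oxy]-2,6-dimethyloct-2-enoic acid | OC(=O)/C(C)=C/CC[C@H](C)CCO[Si](C)(C)C(C)(C)C | intermediate
26 | (4R,4aS,6R,7S,7aR)-2,4,7-trimethyl-octahydro-1H-cyclopenta[c]pyridin-6-yl (2E,6S)-8-[(tert-butyldimethylsilyl)oxy]-2,6-dimethyloct-2-enoate | C/C(=C\CC[C@H](C)CCO[Si](C)(C)C(C)(C)C)C(=O)O[C@@H]1C[C@@H]2[C@@H](CN(C)C[C@@H]2C)[C@@H]1C | intermediate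
27 | (4R,4aS,6R,7S,7aR)-2,4,7-trimethyl-octahydro-1H-cyclopenta[c]pyridin-6-yl (2E,6S)-8-hydroxy-2,6-dimethyloct-2-enoate | C/C(=C\CC[C@H](C)CCO)C(=O)O[C@@H]1C[C@@H]2[C@@H](CN(C)C[C@@H]2C)[C@@H]1C | target

**Step count**
Total: 18 steps. Longest linear sequence: 14 steps (steps 1–12, 17, 18); the side-chain acid takes 4 steps (13–16).

**Steps most likely to fail**

Step 10. What may go wrong is hydrogen transfer from the stannane to the C5 radical before ring closure, which would give the uncyclised methyl ketone, and weak facial discrimination when hydrogen is delivered to the C4 radical. The fallback keeps the same C4a–C5 bond formation but removes the hydride and sets C4 by hydrogenation. It sets out from 15: halide exchange (NaI, acetone) should give the iodomethyl ketone methyl (3R)-3-(4-iodo-3-oxobutan-2-yl)-5-methyl-3,6-dihydro-2H-pyridine-1-carboxylate F1. Iodine-atom-transfer cyclisation (catalytic (Bu3Sn)2, hν, PhH) should then give the cis-fused tertiary iodide methyl 4-iodo-4,7-dimethyl-6-oxo-octahydro-2H-cyclopenta[c]pyridine-2-carboxylate F2. DBU should remove HI to give methyl 7-methyl-4-methylidene-6-oxo-octahydro-2H-cyclopenta[c]pyridine-2-carboxylate F3, together with endocyclic alkene isomers that converge in the next operation. Hydrogenation from the convex face (H2, Pd/C, EtOAc) should set C4, and NaOMe/MeOH equilibration of C7 brings the material back to the route at 17.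

Step 4. What may go wrong is erosion of the branched-to-linear ratio or of the enantioselectivity with this N-tethered carbonate. The fallback replaces catalyst control by a stereospecific substitution. It sets out from 2: opening of commercial (S)-2-vinyloxirane at its terminal carbon with excess 2 (iPrOH, 60 °C) should give (2S)-1-[(2-methylprop-2-enyl)amino]but-3-en-2-ol F4. Methoxycarbonylation of both nitrogen and oxygen (ClCO2Me, pyridine, DMAP) should give methyl N-[(2S)-2-(methoxycarbonyloxy)but-3-enyl]-N-(2-methylprop-2-enyl)carbamate F5. Rhodium-catalysed allylic alkylation (RhCl(PPh3)3, P(OMe)3, sodium dimethyl malonate, THF, 30 °C) proceeds with net retention at the secondary carbonate and should return to the route at 8.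

Step 17. What may go wrong is elimination, or failure of the SN2 displacement at the hindered C6 alkoxyphosphonium ion when the nucleophile is the valuable, weakly acidic enoic acid and a basic amine is present. The fallback moves the inversion to the neutral carbamate stage with a small, acidic partner and forms the ester by acyl transfer with retention. It sets out from 18: Mitsunobu reaction with 4-nitrobenzoic acid (PPh3, DIAD, toluene) should give methyl (4R,4aS,6R,7S,7aR)-4,7-dimethyl-6-(4-nitrobenzoyloxy)-octahydro-2H-cyclopenta[c]pyridine-2-carboxylate F6. Methanolysis (K2CO3, MeOH) should give methyl (4R,4aS,6R,7S,7aR)-6-hydroxy-4,7-dimethyl-octahydro-2H-cyclopenta[c]pyridine-2-carboxylate F7. LiAlH4 should give (4R,4aS,6R,7S,7aR)-2,4,7-trimethyl-octahydro-1H-cyclopenta[c]pyridin-6-ol F8. Yamaguchi esterification of F8 with 25 (2,4,6-trichlorobenzoyl chloride, Et3N, then DMAP, toluene) returns to the route at 26.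

**Further compounds**
F1 | step 10 | methyl (3R)-3-(4-iodo-3-oxobutan-2-yl)-5-methyl-3,6-dihydro-2H-pyridine-1-carboxylate, both side-chain epimers | COC(=O)N1C[C@H](C=C(C)C1)C(C)C(=O)CI
F2 | step 10 | methyl 4-iodo-4,7-dimethyl-6-oxo-octahydro-2H-cyclopenta[c]pyridine-2-carboxylate, cis-fused with ring-fusion hydrogens as in 17, C4 and C7 epimers | O=C1C[C@@H]2[C@@H](CN(C(=O)OC)CC2(C)I)C1C
F3 | step 10 | methyl 7-methyl-4-methylidene-6-oxo-octahydro-2H-cyclopenta[c]pyridine-2-carboxylate, cis-fused with ring-fusion hydrogens as in 17, C7 epimers | O=C1C[C@@H]2[C@@H](CN(C(=O)OC)CC2=C)C1C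
F4 | step 4 | (2S)-1-[(2-methylprop-2-enyl)amino]but-3-en-2-ol | C=C[C@H](O)CNCC(C)=C
F5 | step 4 | methyl N-[(2S)-2-(methoxycarbonyloxy)but-3-enyl]-N-(2-methylprop-2-enyl)carbamate | C=C[C@H](OC(=O)OC)CN(CC(C)=C)C(=O)OC
F6 | step 17 | methyl (4R,4aS,6R,7S,7aR)-4,7-dimethyl-6-(4-nitrobenzoyloxy)-octahydro-2H-cyclopenta[c]pyridine-2-carboxylate | O=C(O[C@@H]1C[C@@H]2[C@@H](CN(C(=O)OC)C[C@@H]2C)[C@@H]1C)c1ccc(cc1)[N+](=O)[O-]
F7 | step 17 | methyl (4R,4aS,6R,7S,7aR)-6-hydroxy-4,7-dimethyl-octahydro-2H-cyclopenta[c]pyridine-2-carboxylate | O[C@@H]1C[C@@H]2[C@@H](CN(C(=O)OC)C[C@@H]2C)[C@@H]1C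
F8 | step 17 | (4R,4aS,6R,7S,7aR)-2,4,7-trimethyl-octahydro-1H-cyclopenta[c]pyridin-6-ol | O[C@@H]1C[C@@H]2[C@@H](CN(C)C[C@@H]2C)[C@@H]1C
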